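**Retrosynthetic overview**
- The target is released in one acidic operation from an α‑epoxide whose O6 and O8 are tied in a diisopropylsilaketal: the O5 angelate opens the epoxide at C4 (giving 3α‑OH, 4β‑OH) while the silicon groups hydrolyse.
- The epoxide comes from a bis‑angelate made by double acylation of a diol (O5–H, O10–H); the C10 carbinol comes from a ketone by CBS reduction.
- Key disconnection C1–C7: a vinyl radical at C7, held by an O6–Si–O8 tether, closes onto the diene terminus C1 (7‑exo), setting C1, the C7 methylene and the C3=C4 alkene in one step.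
- The tethered precursor is assembled from toluene cis‑dihydrodiol (C5, C6 and the carbocycle, from toluene) and a bromovinyl aldol (C8) made from 2‑bromoacrolein and an enol silane of 3‑hydroxy‑3‑methylbutan‑2‑one.
- Ring order: the six‑membered carbocycle is the dearomatized arene (step 1); the temporary seven‑membered silaketal ring closes in the radical step; the epoxide is formed in step 9; both temporary rings are opened in step 10.

Locants used in names: ring C1–C6 (C1 bears the side chain, C4 the methyl, C3–C6 the oxygens), side chain C7(=C14H2)–C8–C9–C10–C11(CH3)2; β is the ring face carrying O5 and O6.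

Assumption: the (S)‑tryptophan‑derived catalyst of step 4 is taken to leave the re face of the bound formyl group of 2‑bromoacrolein open (the sense it shows in cycloadditions of this aldehyde); its mirror image would be used if the rotation of 9 showed otherwise.

**Step 1**
Reactants: 1 toluene
Product: 2 (1S,2R)-3-methylcyclohexa-3,5-diene-1,2-diol
Conditions: whole cells of E. coli JM109(pDTG601) expressing toluene dioxygenase, toluene vapour feed, air, glucose‑fed mineral salts medium, pH 6.8, 35 °C; EtOAc extraction
Reagents that add atoms: dioxygen, O=O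
Why: Enzymatic arene cis‑dihydroxylation adds O2 across the 2,3‑bond and the enzyme fixes both carbinol centres (1S,2R, >99% ee), which become C6 and C5 of the target with the methyl carbon as C4.

**Step 2**
Reactants: 3 acrolein (prop-2-enal)
Product: 5 2-bromoacrolein (2-bromoprop-2-enal), via 2,3-dibromopropanal 4 (not isolated)
Conditions: Br2, CH2Cl2, −78 → 0 °C; then Et3N, 0 °C; distil, use fresh
Reagents that add atoms: bromine, BrBr
Why: Bromination of the enal C=C followed by amine‑induced dehydrobromination (E1cB) of the α‑bromo aldehyde gives the α‑bromo enal; no stereocentre is formed.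

**Step 3**
Reactants: 6 3-hydroxy-3-methylbutan-2-one
Product: 7 3-methyl-2,3-bis(trimethylsilyloxy)but-1-ene
Conditions: TMSOTf (2.2 equiv), Et3N (3 equiv), CH2Cl2, 0 °C
Reagents that add atoms: trimethylsilyl trifluoromethanesulfonate, C[Si](C)(C)OS(=O)(=O)C(F)(F)F
Why: Soft enolization (silyl enol ether formation) can only occur toward the methyl group because the other α‑carbon is quaternary, and the tertiary hydroxyl is silylated in the same operation.

**Step 4**
Reactants: 7 3-methyl-2,3-bis(trimethylsilyloxy)but-1-ene; 5 2-bromoacrolein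
Product: 9 (5R)-6-bromo-5-hydroxy-2-methyl-2-(trimethylsilyloxy)hept-6-en-3-one, via bis-silyl aldol 8 (not isolated)
Conditions: (S)-2-butyl-4-(1H-indol-3-ylmethyl)-3-(4-methylbenzenesulfonyl)-1,3,2-oxazaborolidin-5-one (20 mol %), EtCN, −78 °C; then AcOH/THF/H2O (3:1:1), 0 °C
Reagents that add atoms: none
Why: Catalytic asymmetric Mukaiyama aldol addition in which the boron Lewis acid binds the aldehyde and the enol silane attacks the open re face, setting C8 as R; the mild acid work‑up frees the secondary hydroxyl and leaves the tertiary TMS ether.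

**Step 5**
Reactants: 9 (5R)-6-bromo-5-hydroxy-2-methyl-2-(trimethylsilyloxy)hept-6-en-3-one; 2 (1S,2R)-3-methylcyclohexa-3,5-diene-1,2-diol
Product: 11 tethered bromodiene (diisopropylsilaketal joining O8 of 9 to the distal oxygen O6 of 2; O5–H free), via chlorosilyl ether 10 (not isolated)
Conditions: iPr2SiCl2 (3 equiv), Et3N, DMAP (cat.), CH2Cl2, 0 °C; excess silane removed in vacuo; then 2 (1.2 equiv), imidazole, CH2Cl2/DMF, −20 → 0 °C; Et3N‑deactivated silica
Reagents that add atoms: dichlorodiisopropylsilane, CC(C)[Si](Cl)(Cl)C(C)C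
Why: Stepwise nucleophilic substitution at silicon (unsymmetrical silaketal formation) in which the only secondary hydroxyl of 9 takes the first chloride and the bulky chlorosilane 10 then silylates the less hindered hydroxyl of 2, the one remote from the methyl‑bearing carbon, as bulky silyl chlorides do with these diene diols; no stereocentre is formed.

**Step 6**
Reactants: 11 tethered bromodiene
Product: 12 cyclized keto alcohol (cyclohex-3-ene cis-fused at C1/C6 to the seven-membered C6–O–Si(iPr)2–O–C8–C7(=CH2)–C1 ring; 1R,5R,6S,8R)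
Conditions: Bu3SnH (1.3 equiv, syringe pump, 8 h), AIBN (azobisisobutyronitrile, 0.2 equiv), PhH (0.005 M), 80 °C
Reagents that add atoms: none
Why: Proposed new method: a 7‑exo‑trig vinyl‑radical cyclization through an O–Si–O tether onto a cyclohexadiene is not documented as such, the closest known reactions being bromoacetal‑ and silicon‑tethered radical cyclizations (5‑exo Ueno–Stork type and silaketal‑tethered closures of 7‑ to 9‑membered rings); Bu3Sn• abstracts Br, the σ‑vinyl radical at C7 adds to the diene terminus C1 (the only mode that gives an allyl radical), the tether hanging from the β‑oxygen at C6 reaches the β‑face so C1 is set cis to O6 (1R), and the allyl radical takes H from Bu3SnH at its less hindered secondary end C2, leaving the trisubstituted C3=C4 alkene.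

**Step 7**
Reactants: 12 cyclized keto alcohol
Product: 13 cyclized diol (as 12 with C10 ketone reduced to the 10R alcohol)
Conditions: (S)-1-methyl-3,3-diphenyltetrahydro-1H,3H-pyrrolo[1,2-c][1,3,2]oxazaborole ((S)-Me-CBS, 0.5 equiv), catecholborane (3 equiv), PhMe, −78 °C; MeOH, then pH 7 buffer
Reagents that add atoms: none
Why: Corey–Bakshi–Shibata reduction in which the catalyst distinguishes the bulky C(CH3)2OSiMe3 group from the CH2 arm and delivers hydride to give 10R (the same sense as acetophenone to (R)-1-phenylethanol), while catecholborane at −78 °C does not hydroborate the two alkenes.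

**Step 8**
Reactants: 13 cyclized diol
Product: 15 bis-angelate (O5 and O10 esterified with (Z)-2-methylbut-2-enoyl), via 5-O-monoangelate 14 (not isolated)
Conditions: angelic acid (6 equiv), 2,4,6-trichlorobenzoyl chloride (6 equiv), Et3N (12 equiv), PhMe, rt, 2 h; then 13, 80 °C
Reagents that add atoms: angelic acid, C/C=C(/C)C(=O)O
Why: Yamaguchi‑type esterification through the 2,4,6‑trichlorobenzoyl mixed anhydride acylates the only two reactive hydroxyls (allylic O5 first, then hindered O10) without the nucleophilic catalysis that isomerizes angelate to tiglate; the tertiary oxygens are blocked or unreactive and no stereocentre is touched.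

**Step 9**
Reactants: 15 bis-angelate
Product: 16 3α,4α-epoxide (1R,3S,4S,5S,6S,8R,10R)
Conditions: mCPBA (1.1 equiv), NaHCO3, CH2Cl2, −20 → 0 °C
Reagents that add atoms: 3-chloroperoxybenzoic acid, O=C(OO)c1cccc(Cl)c1
Why: Prilezhaev epoxidation picks the trisubstituted C3=C4 alkene (the angelates are electron‑poor, the exocyclic methylene is only 1,1‑disubstituted and shielded by the silaketal) and attacks the α‑face because O5, O6 and C7 all sit on the β‑face, which fixes the C3–O bond as α.

**Step 10**
Reactants: 16 3α,4α-epoxide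
Product: 18 CNP0108485.1 (1R,3S,4R,5S,6S,8R,10R; 5,10-di-O-angelate of the 3,4,5,6,8,10,11-heptol), via silylated 3,4-diol 17 (not isolated)
Conditions: TFA/H2O/THF (1:1:4), 0 °C → rt
Reagents that add atoms: water, O
Why: Acid‑catalysed epoxide hydrolysis with neighbouring‑group participation, in which the β‑angelate carbonyl at C5 opens the protonated epoxide at tertiary C4 from the β‑face (inversion) through a cis‑fused dioxolanylium ion that water returns to the secondary ester, giving 4β‑OH (4R) and retaining 3α‑OH (3S); the same aqueous acid hydrolyses the silaketal and the TMS ether.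

**Compound list**
1 | toluene | Cc1ccccc1 | starting material
2 | (1S,2R)-3-methylcyclohexa-3,5-diene-1,2-diol | CC1=CC=C[C@H](O)[C@@H]1O | intermediate
3 | acrolein (prop-2-enal) | C=CC=O | starting material
4 | 2,3-dibromopropanal (racemic) | O=CC(Br)CBr | intermediate (not isolated)
5 | 2-bromoacrolein (2-bromoprop-2-enal) | C=C(Br)C=O | intermediate
6 | 3-hydroxy-3-methylbutan-2-one | CC(=O)C(C)(C)O | starting material
7 | 3-methyl-2,3-bis(trimethylsilyloxy)but-1-ene | C=C(O[Si](C)(C)C)C(C)(C)O[Si](C)(C)C | intermediate
8 | (5R)-6-bromo-2-methyl-2,5-bis(trimethylsilyloxy)hept-6-en-3-one | C=C(Br)[C@H](O[Si](C)(C)C)CC(=O)C(C)(C)O[Si](C)(C)C | intermediate (not isolated)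
9 | (5R)-6-bromo-5-hydroxy-2-methyl-2-(trimethylsilyloxy)hept-6-en-3-one | C=C(Br)[C@H](O)CC(=O)C(C)(C)O[Si](C)(C)C | intermediate
10 | (5R)-6-bromo-5-[chloro(diisopropyl)silyl]oxy-2-methyl-2-(trimethylsilyloxy)hept-6-en-3-one | C=C(Br)[C@H](O[Si](Cl)(C(C)C)C(C)C)CC(=O)C(C)(C)O[Si](C)(C)C | intermediate (not isolated)
11 | (5R)-6-bromo-5-[({[(1S,6R)-6-hydroxy-5-methylcyclohexa-2,4-dien-1-yl]oxy}diisopropylsilyl)oxy]-2-methyl-2-(trimethylsilyloxy)hept-6-en-3-one | CC1=CC=C[C@H](O[Si](C(C)C)(C(C)C)O[C@H](CC(=O)C(C)(C)O[Si](C)(C)C)C(Br)=C)[C@@H]1O | intermediate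
12 | cyclized keto alcohol: 4-methylcyclohex-3-ene (C1–C6) with 5β-OH, cis-fused at C1/C6 to the ring C6–O–Si(iPr)2–O–C8–C7(=CH2)–C1; C8 bears CH2C(=O)C(CH3)2OSiMe3; 1R,5R,6S,8R | C=C1[C@@H](CC(=O)C(C)(C)O[Si](C)(C)C)O[Si](C(C)C)(C(C)C)O[C@@H]2[C@H](O)C(C)=CC[C@H]12 | intermediate
13 | cyclized diol: as 12 with C10 as the 10R carbinol | C=C1[C@@H](C[C@@H](O)C(C)(C)O[Si](C)(C)C)O[Si](C(C)C)(C(C)C)O[C@@H]2[C@H](O)C(C)=CC[C@H]12 | intermediate
14 | 5-O-monoangelate of 13 | C=C1[C@@H](C[C@@H](O)C(C)(C)O[Si](C)(C)C)O[Si](C(C)C)(C(C)C)O[C@@H]2[C@H](OC(=O)/C(C)=C\C)C(C)=CC[C@H]12 | intermediate (not isolated)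
15 | 5,10-di-O-angelate of 13 | C=C1[C@@H](C[C@@H](OC(=O)/C(C)=C\C)C(C)(C)O[Si](C)(C)C)O[Si](C(C)C)(C(C)C)O[C@@H]2[C@H](OC(=O)/C(C)=C\C)C(C)=CC[C@H]12 | intermediate
16 | 3α,4α-epoxide of 15 (1R,3S,4S,5S,6S,8R,10R) | C=C1[C@@H](C[C@@H](OC(=O)/C(C)=C\C)C(C)(C)O[Si](C)(C)C)O[Si](C(C)C)(C(C)C)O[C@@H]2[C@H](OC(=O)/C(C)=C\C)[C@@]3(C)O[C@H]3C[C@H]12 | intermediate
17 | silylated 3α,4β-diol (epoxide opened; silaketal and TMS ether still in place) | C=C1[C@@H](C[C@@H](OC(=O)/C(C)=C\C)C(C)(C)O[Si](C)(C)C)O[Si](C(C)C)(C(C)C)O[C@@H]2[C@H](OC(=O)/C(C)=C\C)[C@](C)(O)[C@@H](O)C[C@H]12 | intermediate (not isolated)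
18 | CNP0108485.1 | C=C([C@H](O)C[C@@H](OC(=O)/C(C)=C\C)C(C)(C)O)[C@H]1C[C@H](O)[C@@](C)(O)[C@@H](OC(=O)/C(C)=C\C)[C@H]1O | target

**Step count and risks**
Total steps: 10. Longest linear sequence: 8 (steps 2 or 3, then 4–10).

Most likely to fail:

1. Step 6 (radical cyclization). The 7‑exo closure competes with 1,5‑hydrogen transfer from an Si–CH(CH3)2 group and with direct reduction of the vinyl radical. The C8 substituent may also be mismatched with the ring, and hydrogen delivery to the allyl radical could occur in part at C4. Fallback: setting out from 11, close the same bond by an intramolecular reductive Heck reaction (Pd(OAc)2, PPh3, HCO2Na, Et4NCl, DMF, 80 °C). Zerovalent palladium inserts into the C7–Br bond, syn‑carbopalladation of the diene at C1 from the tethered β‑face gives a π‑allylpalladium species, and formate delivers hydride to the less substituted terminus C2. This comes back to the route at 12 and makes no new compound (F0).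

2. Step 5 (regioselective silaketal formation on the acid‑sensitive diene diol). Silylation at O5 instead of O6, or aromatization of 2, would erode the yield. Fallback: setting out from 2, heat with Bu2SnO in MeOH to form the dibutylstannylene acetal of 2 F1, then treat it with chlorosilyl ether 10 (made as in step 5) in CH2Cl2 at −20 °C. Stannylene acetals of cis‑diols transfer electrophiles to the pseudoequatorial oxygen, which here is the distal O6 because the O5 substituent is held pseudoaxial by the neighbouring methyl. Aqueous work‑up comes back to the route at 11.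

3. Step 8 (double angeloylation). O10 is next to a quaternary carbon, so acylation may stall or need forcing conditions that isomerize angelate to tiglate. Fallback: setting out from 13, esterify both hydroxyls with 2-[bis(2,2,2-trifluoroethoxy)phosphoryl]propanoic acid (EDC·HCl, DMAP, CH2Cl2) to give the bis(phosphonopropionate) of 13 F2. Then build both Z‑alkenes by Still–Gennari olefination with acetaldehyde (KN(SiMe3)2, 18‑crown‑6, THF, −78 °C). This comes back to the route at 15.

**Further compounds**
F0 | step 6 | none | none
F1 | step 5 | dibutylstannylene acetal of 2 (2,2-dibutyl-4-methyl-3a,7a-dihydro-1,3,2-benzodioxastannole, cis, carbinol centres as in 2) | CC1=CC=C[C@@H]2O[Sn](CCCC)(CCCC)O[C@H]12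
F2 | step 8 | O5,O10-bis[2-(bis(2,2,2-trifluoroethoxy)phosphoryl)propanoate] of 13 (epimers at the phosphonate α-carbons) | C=C1[C@@H](C[C@@H](OC(=O)C(C)P(=O)(OCC(F)(F)F)OCC(F)(F)F)C(C)(C)O[Si](C)(C)C)O[Si](C(C)C)(C(C)C)O[C@@H]2[C@H](OC(=O)C(C)P(=O)(OCC(F)(F)F)OCC(F)(F)F)C(C)=CC[C@H]12
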